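**Assumption:**
Atoms carry the macrolide numbering (C1 lactone carbonyl to C25, side chain C26–C36), TES = triethylsilyl, Ipc = isopinocampheyl. Where an antipode of a chiral reagent or ligand is named ((R,R)-Taniaphos, (−)- or (+)-Ipc2BOMe, D-fructose-derived Shi ketone, D-(−)-diisopropyl tartrate), it is the one the accepted selectivity model predicts for the configuration in the SMILES, to be confirmed on the first batch.

**Retrosynthetic overview**
1. 58 ⇒ 57 (four TES groups off); 57 ⇒ seco dialdehyde 54 by cutting C6–C7: Cp2TiCl-mediated ketyl-radical (pinacol) macrocyclisation closes the 26-membered ring and sets C6 and C7 together.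
2. 54 ⇒ acid 45 (C1–C6, from furan and ethyl diazoacetate) + alcohol 52 (C7–C36) by Yamaguchi esterification at O25.
3. 52 ⇒ C25–C26 (CrCl2/NiCl2 coupling of vinyl iodide 40 with aldehyde 50) and C17–C18 (chelation-controlled addition of the dienylmagnesium from iodide 23 to α-methoxy aldehyde 12).
4. Fragment W = 12 (glycidol, butenyl Grignard, copper-catalysed allylic methylation, two cross-metatheses); fragment E = 23 (methyl glycerate, Z-crotylboration, cross-metathesis, Takai); fragment S = 40 (butanal, methoxyallylboration, allenylboration, Shi epoxidation, hydrozirconation–iodination).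
5. Ring order: epoxide ring first (step 22, in fragment S); 26-membered lactone ring last (step 32).

**Fragment W (C7–C17)**

Step 1
Reactants: 1 (S)-glycidol
Product: 2 (R)-triethyl(oxiran-2-ylmethoxy)silane
Conditions: TESCl, imidazole, CH2Cl2, 0 °C
Reagents that add atoms: chlorotriethylsilane, CC[Si](Cl)(CC)CC
Why: O-silylation of the primary alcohol leaves the epoxide and its stereocentre (later C16) untouched.

Step 2
Reactants: 2 (R)-triethyl(oxiran-2-ylmethoxy)silane; 3 but-3-en-1-ylmagnesium bromide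
Product: 4 (R)-1-(triethylsilyloxy)hept-6-en-2-ol
Conditions: CuI (10 mol%), THF, −40 → −20 °C; aq. NH4Cl
Reagents that add atoms: none
Why: Copper-catalysed Grignard opening of the terminal epoxide (SN2 at the CH2 carbon) does not touch the stereocentre.

Step 3
Reactants: 4 (R)-1-(triethylsilyloxy)hept-6-en-2-ol
Product: 5 (R)-triethyl[(2-methoxyhept-6-en-1-yl)oxy]silane
Conditions: Me3OBF4, 1,8-bis(dimethylamino)naphthalene, CH2Cl2, rt
Reagents that add atoms: trimethyloxonium tetrafluoroborate, C[O+](C)C.F[B-](F)(F)F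
Why: O-methylation with Meerwein salt proceeds without an alkoxide, so the neighbouring TES group cannot migrate.

Step 4
Reactants: 5 (R)-triethyl[(2-methoxyhept-6-en-1-yl)oxy]silane; 6 (E)-1,4-dibromobut-2-ene
Product: 7 triethyl{[(2R,6E)-8-bromo-2-methoxyoct-6-en-1-yl]oxy}silane
Conditions: second-generation Hoveyda–Grubbs catalyst (2 mol%), 6 (3 equiv), CH2Cl2, 40 °C
Reagents that add atoms: none
Why: Olefin cross-metathesis of the terminal alkene with excess dibromobutene gives the E-allylic bromide.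

Step 5
Reactants: 7 triethyl{[(2R,6E)-8-bromo-2-methoxyoct-6-en-1-yl]oxy}silane
Product: 8 triethyl{[(2R,6R)-2-methoxy-6-methyloct-7-en-1-yl]oxy}silane
Conditions: MeMgBr, CuBr·SMe2 (1 mol%), (R,R)-Taniaphos (1.2 mol%), CH2Cl2, −75 °C
Reagents that add atoms: methylmagnesium bromide, C[Mg]Br
Why: Copper-catalysed asymmetric allylic alkylation (SN2′) gives the branched alkene and sets C12 (R) under ligand control.

Step 6
Reactants: 8 triethyl{[(2R,6R)-2-methoxy-6-methyloct-7-en-1-yl]oxy}silane; 9 methacrolein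
Product: 10 (2E,4R,8R)-8-methoxy-2,4-dimethyl-9-(triethylsilyloxy)non-2-enal
Conditions: second-generation Hoveyda–Grubbs catalyst (5 mol%), 9 (10 equiv), CH2Cl2, 40 °C
Reagents that add atoms: none
Why: Cross-metathesis of the only terminal alkene with methacrolein gives the thermodynamically preferred E trisubstituted enal (C10=C11).

Step 7
Reactants: 10 (2E,4R,8R)-8-methoxy-2,4-dimethyl-9-(triethylsilyloxy)non-2-enal
Product: 11 (2E,4E,6R,10R)-N,10-dimethoxy-N,4,6-trimethyl-11-(triethylsilyloxy)undeca-2,4-dienamide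
Conditions: (EtO)2P(O)CH2C(O)N(OMe)Me, NaH, THF, 0 °C → rt
Reagents that add atoms: diethyl {2-[methoxy(methyl)amino]-2-oxoethyl}phosphonate, CCOP(=O)(OCC)CC(=O)N(C)OC
Why: Horner–Wadsworth–Emmons olefination gives the E C8=C9 alkene and leaves C7 as a Weinreb amide that survives the later organometallic steps.

Step 8
Reactants: 11 (2E,4E,6R,10R)-N,10-dimethoxy-N,4,6-trimethyl-11-(triethylsilyloxy)undeca-2,4-dienamide
Product: 12 (2E,4E,6R,10R)-N,10-dimethoxy-N,4,6-trimethyl-11-oxoundeca-2,4-dienamide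
Conditions: (COCl)2, DMSO, CH2Cl2, −78 → −30 °C; Et3N
Reagents that add atoms: none
Why: Swern conditions convert a primary TES ether directly into the aldehyde (oxidative desilylation), so no separate deprotection is needed.

**Fragment E (C18–C25)**

Step 9
Reactants: 13 methyl (S)-2,3-dihydroxypropanoate
Product: 14 methyl (S)-2-hydroxy-3-(triethylsilyloxy)propanoate
Conditions: TESCl (1.0 equiv), imidazole, CH2Cl2, −20 °C
Reagents that add atoms: chlorotriethylsilane, CC[Si](Cl)(CC)CC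
Why: Silylation is selective for the primary over the secondary hydroxyl at low temperature.

Step 10
Reactants: 14 methyl (S)-2-hydroxy-3-(triethylsilyloxy)propanoate
Product: 15 methyl (S)-2-methoxy-3-(triethylsilyloxy)propanoate
Conditions: Me3OBF4, 1,8-bis(dimethylamino)naphthalene, CH2Cl2, rt
Reagents that add atoms: trimethyloxonium tetrafluoroborate, C[O+](C)C.F[B-](F)(F)F
Why: Non-basic O-methylation preserves the α-stereocentre (later C24) and avoids silyl migration.

Step 11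
Reactants: 15 methyl (S)-2-methoxy-3-(triethylsilyloxy)propanoate
Product: 16 (S)-2-methoxy-3-(triethylsilyloxy)propanal
Conditions: DIBAL (1.1 equiv), CH2Cl2, −78 °C; aq. potassium sodium tartrate
Reagents that add atoms: none
Why: DIBAL half-reduction of an α-alkoxy ester stops at the chelated hemiacetal, which gives the aldehyde on work-up.

Step 12
Reactants: 16 (S)-2-methoxy-3-(triethylsilyloxy)propanal; 17 cis-but-2-ene
Product: 20 (2S,3S,4R)-2-methoxy-4-methyl-1-(triethylsilyloxy)hex-5-en-3-ol, via (Z)-but-2-enylpotassium 18 (not isolated), via (Z)-crotyl-diisopinocampheylborane 19 (not isolated)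
Conditions: 17, n-BuLi, KOt-Bu, THF, −78 → −45 °C; (−)-Ipc2BOMe, −78 °C; BF3·OEt2; 16, −78 °C; ethanolamine
Reagents that add atoms: none
Why: Brown Z-crotylboration; the chair transition state turns Z geometry into the 22,23-syn relationship, and the (−)-Ipc groups select the aldehyde face that gives 23S (reagent control).

Step 13
Reactants: 20 (2S,3S,4R)-2-methoxy-4-methyl-1-(triethylsilyloxy)hex-5-en-3-ol
Product: 21 (2S,3S,4R)-2-methoxy-4-methyl-1,3-bis(triethylsilyloxy)hex-5-ene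
Conditions: TESOTf, 2,6-lutidine, CH2Cl2, −78 °C
Reagents that add atoms: triethylsilyl triflate, CC[Si](CC)(CC)OS(=O)(=O)C(F)(F)F
Why: Silyl triflate silylation caps the hindered secondary alcohol.

Step 14
Reactants: 21 (2S,3S,4R)-2-methoxy-4-methyl-1,3-bis(triethylsilyloxy)hex-5-ene; 9 methacrolein
Product: 22 (2E,4R,5S,6S)-6-methoxy-2,4-dimethyl-5,7-bis(triethylsilyloxy)hept-2-enal
Conditions: second-generation Hoveyda–Grubbs catalyst (10 mol%), 9 (10 equiv), CH2Cl2, 40 °C
Reagents that add atoms: none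
Why: Cross-metathesis with methacrolein converts the vinyl group into the E enal (C20=C21) in one step.

Step 15
Reactants: 22 (2E,4R,5S,6S)-6-methoxy-2,4-dimethyl-5,7-bis(triethylsilyloxy)hept-2-enal
Product: 23 (1E,3E,5R,6S,7S)-1-iodo-7-methoxy-3,5-dimethyl-6,8-bis(triethylsilyloxy)octa-1,3-diene
Conditions: CrCl2 (6 equiv), CHI3 (2 equiv), THF, 0 °C → rt
Reagents that add atoms: iodoform, IC(I)I
Why: Takai olefination homologates the enal to the (E)-dienyl iodide (C18=C19).

**Fragment S (C26–C36)**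

Step 16
Reactants: 24 butanal; 25 allyl methyl ether
Product: 28 (3S,4S)-3-methoxyhept-1-en-4-ol, via (Z)-3-methoxyallyllithium 26 (not isolated), via (Z)-3-methoxyallyl-diisopinocampheylborane 27 (not isolated)
Conditions: 25, s-BuLi, THF, −78 °C; (+)-Ipc2BOMe; BF3·OEt2; 24, −78 °C; ethanolamine
Reagents that add atoms: none
Why: Brown (Z)-γ-methoxyallylboration; the Z enol ether gives the 32,33-syn product through a chair transition state, and the (+)-Ipc groups set the absolute configuration (33S).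

Step 17
Reactants: 28 (3S,4S)-3-methoxyhept-1-en-4-ol
Product: 29 triethyl{[(3S,4S)-3-methoxyhept-1-en-4-yl]oxy}silane
Conditions: TESOTf, 2,6-lutidine, CH2Cl2, −78 °C
Reagents that add atoms: triethylsilyl triflate, CC[Si](CC)(CC)OS(=O)(=O)C(F)(F)F
Why: Silylation protects O33 for the rest of the route.

Step 18
Reactants: 29 triethyl{[(3S,4S)-3-methoxyhept-1-en-4-yl]oxy}silane
Product: 31 (2R,3S)-2-methoxy-3-(triethylsilyloxy)hexanal, via secondary ozonide 30 (not isolated)
Conditions: O3, CH2Cl2, −78 °C; PPh3, −78 °C → rt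
Reagents that add atoms: ozone, O=[O+][O-]
Why: Ozonolysis with reductive work-up cleaves the only alkene to the α-methoxy aldehyde without touching the stereocentres.

Step 19
Reactants: 31 (2R,3S)-2-methoxy-3-(triethylsilyloxy)hexanal
Product: 32 (2E,4S,5S)-4-methoxy-2-methyl-5-(triethylsilyloxy)oct-2-enal
Conditions: Ph3P=C(Me)CHO, toluene, 80 °C
Reagents that add atoms: 2-(triphenylphosphoranylidene)propanal, CC(C=O)=P(c1ccccc1)(c1ccccc1)c1ccccc1
Why: Wittig olefination with the stabilised ylide gives the E trisubstituted enal (C30=C31).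

Step 20
Reactants: 32 (2E,4S,5S)-4-methoxy-2-methyl-5-(triethylsilyloxy)oct-2-enal; 33 propargyl bromide
Product: 36 (4S,5E,7S,8S)-7-methoxy-5-methyl-8-(triethylsilyloxy)undec-5-en-1-yn-4-ol, via allenylmagnesium bromide 34 (not isolated), via allenyl-diisopinocampheylborane 35 (not isolated)
Conditions: 33, Mg, Et2O, 0 °C; (−)-Ipc2BOMe, −78 °C; 32, −100 → −78 °C; ethanolamine
Reagents that add atoms: none
Why: Brown-type asymmetric propargylboration; the allenylborane adds 1,2 through a six-membered SE2′ transition state, and the (−)-Ipc groups set C29 (S).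

Step 21
Reactants: 36 (4S,5E,7S,8S)-7-methoxy-5-methyl-8-(triethylsilyloxy)undec-5-en-1-yn-4-ol
Product: 37 (4S,5E,7S,8S)-7-methoxy-5-methyl-4,8-bis(triethylsilyloxy)undec-5-en-1-yne
Conditions: TESOTf, 2,6-lutidine, CH2Cl2, −78 °C
Reagents that add atoms: triethylsilyl triflate, CC[Si](CC)(CC)OS(=O)(=O)C(F)(F)F
Why: Silylation protects O29 before the epoxidation.

Step 22
Reactants: 37 (4S,5E,7S,8S)-7-methoxy-5-methyl-4,8-bis(triethylsilyloxy)undec-5-en-1-yne
Product: 38 C26–C36 epoxy alkyne (30,31-epoxide configured as in the target; 29-OTES; 33-OTES)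
Conditions: D-fructose-derived Shi ketone (30 mol%), Oxone (2KHSO5·KHSO4·K2SO4), K2CO3, Bu4NHSO4, MeCN/dimethoxymethane/aq. Na2B4O7–Na2EDTA, 0 °C
Reagents that add atoms: potassium peroxymonosulfate, [K+].[O-]S(=O)(=O)OO
Why: Shi asymmetric epoxidation; the chiral dioxirane attacks the E trisubstituted alkene through the spiro transition state on the face that gives the (30S,31R) epoxide, and the alkyne is inert.

Step 23
Reactants: 38 C26–C36 epoxy alkyne
Product: 40 C26–C36 (E)-vinyl iodide (fragment S), via alkenylzirconocene chloride 39 (not isolated)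
Conditions: Cp2Zr(H)Cl, THF, rt, 20 min; I2, 0 °C
Reagents that add atoms: iodine, [I][I]
Why: Hydrozirconation (syn, terminal) followed by iodinolysis with retention gives the (E)-vinyl iodide.

**Fragment A (C1–C6)**

Step 24
Reactants: 41 furan; 42 ethyl diazoacetate
Product: 44 ethyl (2E,4E)-6-oxohexa-2,4-dienoate, via ethyl (2E,4Z)-6-oxohexa-2,4-dienoate 43 (not isolated)
Conditions: Rh2(OAc)4 (0.5 mol%), furan (excess), rt; then I2 (cat.), CH2Cl2, rt
Reagents that add atoms: none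
Why: Rhodium-carbenoid addition to furan and ring opening give the (2E,4Z)-dienal, which iodine isomerises to the thermodynamic E,E isomer.

Step 25
Reactants: 44 ethyl (2E,4E)-6-oxohexa-2,4-dienoate
Product: 45 (2E,4E)-6-oxohexa-2,4-dienoic acid
Conditions: Me3SnOH, 1,2-dichloroethane, 70 °C; aq. HCl
Reagents that add atoms: trimethyltin hydroxide, C[Sn](C)(C)O
Why: Me3SnOH cleaves the ethyl ester under near-neutral conditions (ester hydrolysis), so the conjugated aldehyde is not attacked.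

**Assembly**

Step 26
Reactants: 23 (1E,3E,5R,6S,7S)-1-iodo-7-methoxy-3,5-dimethyl-6,8-bis(triethylsilyloxy)octa-1,3-diene; 12 (2E,4E,6R,10R)-N,10-dimethoxy-N,4,6-trimethyl-11-oxoundeca-2,4-dienamide
Product: 48 C7–C25 allylic alcohol (C7 Weinreb amide; 17R-OH; 23-OTES; 25-OTES), via dienyllithium 46 (not isolated), via dienylmagnesium bromide 47 (not isolated)
Conditions: 23, t-BuLi (2 equiv), Et2O, −78 °C; MgBr2·OEt2; 12 (1.2 equiv), CH2Cl2/Et2O, −78 °C
Reagents that add atoms: none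
Why: Iodine–lithium exchange, transmetalation and Cram-chelate addition; magnesium bridges the aldehyde and C16 methoxy oxygens and the dienyl group adds anti to the C15 chain, giving 16,17-syn (17R), while the Weinreb amide is inert at −78 °C.

Step 27
Reactants: 48 C7–C25 allylic alcohol
Product: 49 C7–C25 tris-TES ether (17-OTES; 23-OTES; 25-OTES)
Conditions: TESOTf, 2,6-lutidine, CH2Cl2, −78 °C
Reagents that add atoms: triethylsilyl triflate, CC[Si](CC)(CC)OS(=O)(=O)C(F)(F)F
Why: Silylation protects O17 before the C25 terminus is oxidised.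

Step 28
Reactants: 49 C7–C25 tris-TES ether
Product: 50 C7–C25 aldehyde (C25 CHO; 17-OTES; 23-OTES)
Conditions: (COCl)2, DMSO, CH2Cl2, −78 → −30 °C; Et3N
Reagents that add atoms: none
Why: Swern oxidative desilylation is selective for the primary TES ether over the two secondary ones.

Step 29
Reactants: 50 C7–C25 aldehyde; 40 C26–C36 (E)-vinyl iodide
Product: 51 C7–C36 alcohol (25S-OH; C7 Weinreb amide; four secondary TES ethers)
Conditions: CrCl2 (8 equiv), NiCl2 (2 mol%), DMSO, rt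
Reagents that add atoms: none
Why: Nozaki–Hiyama–Kishi coupling; the alkenyl group adds in the Felkin–Anh sense anti to the C24 methoxy group (24,25-anti, 25S) with retention of the E alkene, and epoxide, amide and silyl ethers are tolerated.

Step 30
Reactants: 51 C7–C36 alcohol
Product: 52 C7–C36 dienal (C7 CHO; 25-OH)
Conditions: DIBAL (3 equiv), THF, −78 °C; aq. potassium sodium tartrate
Reagents that add atoms: none
Why: DIBAL reduction of a Weinreb amide stops at the chelated tetrahedral adduct, which releases the dienal on work-up.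

Step 31
Reactants: 52 C7–C36 dienal; 45 (2E,4E)-6-oxohexa-2,4-dienoic acid
Product: 54 seco dialdehyde ester (C6 CHO and C7 CHO; O25 acylated), via mixed anhydride 53 (not isolated)
Conditions: 45, 2,4,6-trichlorobenzoyl chloride, Et3N, toluene, rt; then 52, DMAP, toluene, rt
Reagents that add atoms: none
Why: Yamaguchi esterification through the mixed anhydride acylates the single free hydroxyl (O25) and leaves both aldehydes untouched.

Step 32
Reactants: 54 seco dialdehyde ester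
Product: 57 tetra-TES macrolide (6R,7R)-diol, via bis(titanoxy) diradical 55 (not isolated), via titanium pinacolate 56 (not isolated)
Conditions: Cp2TiCl2 (6 equiv), Mn dust, THF, rt (gives Cp2TiCl); 54 added over 8 h at −78 °C (final 0.5 mM), then −40 °C; aq. NaHCO3
Reagents that add atoms: none
Why: Proposed new method: both aldehydes are conjugated and are reduced by trivalent titanium at −78 °C while epoxide, ester and silyl ethers are not, the two titanium-bound ketyl radicals combine at the carbinol carbons with high dilution favouring the 26-membered ring, and the bulky Cp2Ti(Cl)O groups sit anti in the coupling transition state so that the threo diol forms; the closest known reactions are the threo-selective Cp2TiCl pinacol homocoupling of enals and low-valent-titanium pinacol macrocyclisations of dialdehydes, and since the preference between the two threo faces (6R,7R against 6S,7S) rests only on the resident stereocentres, the isomers are separated and the unwanted one is cleaved back to 54 with NaIO4.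

Step 33
Reactants: 57 tetra-TES macrolide (6R,7R)-diol
Product: 58 CNP0328768.3
Conditions: HF·pyridine, pyridine, THF, 0 °C → rt
Reagents that add atoms: none
Why: Buffered fluoride desilylation removes the four secondary TES ethers without opening the epoxide or the lactone.

**Compound list**

1 | (S)-glycidol | C1[C@@H](O1)CO | starting material
2 | (R)-triethyl(oxiran-2-ylmethoxy)silane | C1[C@@H](O1)CO[Si](CC)(CC)CC | intermediate
3 | but-3-en-1-ylmagnesium bromide | C=CCC[Mg]Br | starting material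
4 | (R)-1-(triethylsilyloxy)hept-6-en-2-ol | C=CCCC[C@@H](O)CO[Si](CC)(CC)CC | intermediate
5 | (R)-triethyl[(2-methoxyhept-6-en-1-yl)oxy]silane | C=CCCC[C@@H](OC)CO[Si](CC)(CC)CC | intermediate
6 | (E)-1,4-dibromobut-2-ene | BrC/C=C/CBr | starting material
7 | triethyl{[(2R,6E)-8-bromo-2-methoxyoct-6-en-1-yl]oxy}silane | BrC/C=C/CCC[C@@H](OC)CO[Si](CC)(CC)CC | intermediate
8 | triethyl{[(2R,6R)-2-methoxy-6-methyloct-7-en-1-yl]oxy}silane | C=C[C@H](C)CCC[C@@H](OC)CO[Si](CC)(CC)CC | intermediate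
9 | methacrolein (2-methylprop-2-enal) | CC(=C)C=O | starting material
10 | (2E,4R,8R)-8-methoxy-2,4-dimethyl-9-(triethylsilyloxy)non-2-enal | O=C/C(C)=C/[C@H](C)CCC[C@@H](OC)CO[Si](CC)(CC)CC | intermediate
11 | (2E,4E,6R,10R)-N,10-dimethoxy-N,4,6-trimethyl-11-(triethylsilyloxy)undeca-2,4-dienamide | CON(C)C(=O)/C=C/C(C)=C/[C@H](C)CCC[C@@H](OC)CO[Si](CC)(CC)CC | intermediate
12 | (2E,4E,6R,10R)-N,10-dimethoxy-N,4,6-trimethyl-11-oxoundeca-2,4-dienamide (fragment W, C7–C17) | CON(C)C(=O)/C=C/C(C)=C/[C@H](C)CCC[C@@H](OC)C=O | intermediate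
13 | methyl (S)-2,3-dihydroxypropanoate (methyl L-glycerate) | COC(=O)[C@H](CO)O | starting material
14 | methyl (S)-2-hydroxy-3-(triethylsilyloxy)propanoate | COC(=O)[C@H](CO[Si](CC)(CC)CC)O | intermediate
15 | methyl (S)-2-methoxy-3-(triethylsilyloxy)propanoate | COC(=O)[C@H](CO[Si](CC)(CC)CC)OC | intermediate
16 | (S)-2-methoxy-3-(triethylsilyloxy)propanal | O=C[C@H](CO[Si](CC)(CC)CC)OC | intermediate
17 | cis-but-2-ene | C/C=C\C | starting material
18 | (Z)-but-2-enylpotassium | C/C=C\C[K] | intermediate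
19 | (Z)-crotyl-diisopinocampheylborane, (−)-Ipc series from (+)-α-pinene | C/C=C\CB([C@@H]1C[C@@H]2C[C@@H](C2(C)C)[C@H]1C)[C@@H]1C[C@@H]2C[C@@H](C2(C)C)[C@H]1C | intermediate
20 | (2S,3S,4R)-2-methoxy-4-methyl-1-(triethylsilyloxy)hex-5-en-3-ol | C=C[C@@H](C)[C@H](O)[C@H](CO[Si](CC)(CC)CC)OC | intermediate
21 | (2S,3S,4R)-2-methoxy-4-methyl-1,3-bis(triethylsilyloxy)hex-5-ene | C=C[C@@H](C)[C@H](O[Si](CC)(CC)CC)[C@H](CO[Si](CC)(CC)CC)OC | intermediate
22 | (2E,4R,5S,6S)-6-methoxy-2,4-dimethyl-5,7-bis(triethylsilyloxy)hept-2-enal | O=C/C(C)=C/[C@@H](C)[C@H](O[Si](CC)(CC)CC)[C@H](CO[Si](CC)(CC)CC)OC | intermediate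
23 | (1E,3E,5R,6S,7S)-1-iodo-7-methoxy-3,5-dimethyl-6,8-bis(triethylsilyloxy)octa-1,3-diene (fragment E, C18–C25) | I/C=C/C(C)=C/[C@@H](C)[C@H](O[Si](CC)(CC)CC)[C@H](CO[Si](CC)(CC)CC)OC | intermediate
24 | butanal | CCCC=O | starting material
25 | allyl methyl ether (3-methoxyprop-1-ene) | COCC=C | starting material
26 | (Z)-3-methoxyallyllithium | CO/C=C\C[Li] | intermediate
27 | (Z)-3-methoxyallyl-diisopinocampheylborane, (+)-Ipc series from (−)-α-pinene | CO/C=C\CB([C@H]1C[C@H]2C[C@H](C2(C)C)[C@@H]1C)[C@H]1C[C@H]2C[C@H](C2(C)C)[C@@H]1C | intermediate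
28 | (3S,4S)-3-methoxyhept-1-en-4-ol | CCC[C@H](O)[C@@H](OC)C=C | intermediate
29 | triethyl{[(3S,4S)-3-methoxyhept-1-en-4-yl]oxy}silane | CCC[C@H](O[Si](CC)(CC)CC)[C@@H](OC)C=C | intermediate
30 | secondary ozonide of 29 (3-substituted 1,2,4-trioxolane, both epimers at the ring carbon) | CCC[C@H](O[Si](CC)(CC)CC)[C@@H](OC)C1OCOO1 | intermediate
31 | (2R,3S)-2-methoxy-3-(triethylsilyloxy)hexanal | CCC[C@H](O[Si](CC)(CC)CC)[C@@H](OC)C=O | intermediate
32 | (2E,4S,5S)-4-methoxy-2-methyl-5-(triethylsilyloxy)oct-2-enal | CCC[C@H](O[Si](CC)(CC)CC)[C@@H](OC)/C=C(C)/C=O | intermediate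
33 | propargyl bromide (3-bromoprop-1-yne) | BrCC#C | starting material
34 | allenylmagnesium bromide | C=C=C[Mg]Br | intermediate
35 | allenyl-diisopinocampheylborane, (−)-Ipc series | C=C=CB([C@@H]1C[C@@H]2C[C@@H](C2(C)C)[C@H]1C)[C@@H]1C[C@@H]2C[C@@H](C2(C)C)[C@H]1C | intermediate
36 | (4S,5E,7S,8S)-7-methoxy-5-methyl-8-(triethylsilyloxy)undec-5-en-1-yn-4-ol | CCC[C@H](O[Si](CC)(CC)CC)[C@@H](OC)/C=C(C)/[C@@H](O)CC#C | intermediate
37 | (4S,5E,7S,8S)-7-methoxy-5-methyl-4,8-bis(triethylsilyloxy)undec-5-en-1-yne | CCC[C@H](O[Si](CC)(CC)CC)[C@@H](OC)/C=C(C)/[C@@H](O[Si](CC)(CC)CC)CC#C | intermediate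
38 | C26–C36 epoxy alkyne: 30,31-epoxide of 37, stereocentres as C29–C33 of the target, 29-OTES, 33-OTES | CCC[C@H](O[Si](CC)(CC)CC)[C@@H](OC)[C@H]1O[C@]1(C)[C@@H](O[Si](CC)(CC)CC)CC#C | intermediate
39 | (E)-alkenylzirconocene chloride from 38 (cyclopentadienyl ligands drawn σ-bonded) | CCC[C@H](O[Si](CC)(CC)CC)[C@@H](OC)[C@H]1O[C@]1(C)[C@@H](O[Si](CC)(CC)CC)C/C=C/[Zr](Cl)(C2C=CC=C2)C2C=CC=C2 | intermediate
40 | C26–C36 (E)-vinyl iodide (fragment S): iodide at C26, 26E, epoxide and stereocentres as in the target, 29-OTES, 33-OTES | CCC[C@H](O[Si](CC)(CC)CC)[C@@H](OC)[C@H]1O[C@]1(C)[C@@H](O[Si](CC)(CC)CC)C/C=C/I | intermediate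
41 | furan | c1ccoc1 | starting material
42 | ethyl diazoacetate | CCOC(=O)C=[N+]=[N-] | starting material
43 | ethyl (2E,4Z)-6-oxohexa-2,4-dienoate | CCOC(=O)/C=C/C=C\C=O | intermediate
44 | ethyl (2E,4E)-6-oxohexa-2,4-dienoate | CCOC(=O)/C=C/C=C/C=O | intermediate
45 | (2E,4E)-6-oxohexa-2,4-dienoic acid (fragment A, C1–C6) | OC(=O)/C=C/C=C/C=O | intermediate
46 | dienyllithium from 23 (lithium at C18) | [Li]/C=C/C(C)=C/[C@@H](C)[C@H](O[Si](CC)(CC)CC)[C@H](CO[Si](CC)(CC)CC)OC | intermediate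
47 | dienylmagnesium bromide from 23 (MgBr at C18) | Br[Mg]/C=C/C(C)=C/[C@@H](C)[C@H](O[Si](CC)(CC)CC)[C@H](CO[Si](CC)(CC)CC)OC | intermediate
48 | C7–C25 allylic alcohol: C7 N-methoxy-N-methylamide, 8E,10E,18E,20E, 17-OH, 23-OTES, 25-OTES, stereocentres as C12, C16, C17, C22, C23, C24 of the target | CON(C)C(=O)/C=C/C(C)=C/[C@H](C)CCC[C@@H](OC)[C@H](O)/C=C/C(C)=C/[C@@H](C)[C@H](O[Si](CC)(CC)CC)[C@H](CO[Si](CC)(CC)CC)OC | intermediate
49 | C7–C25 tris-TES ether: 48 with 17-OTES | CON(C)C(=O)/C=C/C(C)=C/[C@H](C)CCC[C@@H](OC)[C@H](O[Si](CC)(CC)CC)/C=C/C(C)=C/[C@@H](C)[C@H](O[Si](CC)(CC)CC)[C@H](CO[Si](CC)(CC)CC)OC | intermediate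
50 | C7–C25 aldehyde: 49 with C25 as CHO | CON(C)C(=O)/C=C/C(C)=C/[C@H](C)CCC[C@@H](OC)[C@H](O[Si](CC)(CC)CC)/C=C/C(C)=C/[C@@H](C)[C@H](O[Si](CC)(CC)CC)[C@H](C=O)OC | intermediate
51 | C7–C36 alcohol: C7 Weinreb amide, free 25-OH (25S), 26E, epoxide, TES ethers at O17, O23, O29, O33 | CCC[C@H](O[Si](CC)(CC)CC)[C@@H](OC)[C@H]1O[C@]1(C)[C@@H](O[Si](CC)(CC)CC)C/C=C/[C@H](O)[C@H](OC)[C@@H](O[Si](CC)(CC)CC)[C@H](C)/C=C(C)/C=C/[C@@H](O[Si](CC)(CC)CC)[C@H](OC)CCC[C@@H](C)/C=C(C)/C=C/C(=O)N(C)OC | intermediate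
52 | C7–C36 dienal: 51 with C7 as CHO | CCC[C@H](O[Si](CC)(CC)CC)[C@@H](OC)[C@H]1O[C@]1(C)[C@@H](O[Si](CC)(CC)CC)C/C=C/[C@H](O)[C@H](OC)[C@@H](O[Si](CC)(CC)CC)[C@H](C)/C=C(C)/C=C/[C@@H](O[Si](CC)(CC)CC)[C@H](OC)CCC[C@@H](C)/C=C(C)/C=C/C=O | intermediate
53 | (2E,4E)-6-oxohexa-2,4-dienoic 2,4,6-trichlorobenzoic anhydride | O=C/C=C/C=C/C(=O)OC(=O)c1c(Cl)cc(Cl)cc1Cl | intermediate
54 | seco dialdehyde ester: 52 acylated at O25 by the (2E,4E)-6-oxohexa-2,4-dienoyl group (aldehydes at C6 and C7) | CCC[C@H](O[Si](CC)(CC)CC)[C@@H](OC)[C@H]1O[C@]1(C)[C@@H](O[Si](CC)(CC)CC)C/C=C/[C@H](OC(=O)/C=C/C=C/C=O)[C@H](OC)[C@@H](O[Si](CC)(CC)CC)[C@H](C)/C=C(C)/C=C/[C@@H](O[Si](CC)(CC)CC)[C@H](OC)CCC[C@@H](C)/C=C(C)/C=C/C=O | intermediate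
55 | bis(titanoxy) diradical: both aldehydes of 54 as Cp2Ti(Cl)O-bound ketyl radicals | CCC[C@H](O[Si](CC)(CC)CC)[C@@H](OC)[C@H]1O[C@]1(C)[C@@H](O[Si](CC)(CC)CC)C/C=C/[C@H](OC(=O)/C=C/C=C/[CH]O[Ti](Cl)(C2C=CC=C2)C2C=CC=C2)[C@H](OC)[C@@H](O[Si](CC)(CC)CC)[C@H](C)/C=C(C)/C=C/[C@@H](O[Si](CC)(CC)CC)[C@H](OC)CCC[C@@H](C)/C=C(C)/C=C/[CH]O[Ti](Cl)(C2C=CC=C2)C2C=CC=C2 | intermediate
56 | titanium pinacolate: macrocycle with O6 and O7 each bound to Cp2TiCl | CCC[C@H](O[Si](CC)(CC)CC)[C@@H](OC)[C@H]1O[C@]1(C)[C@@H](O[Si](CC)(CC)CC)C/C=C/[C@@H]1OC(=O)/C=C/C=C/[C@@H](O[Ti](Cl)(C2C=CC=C2)C2C=CC=C2)[C@H](O[Ti](Cl)(C2C=CC=C2)C2C=CC=C2)/C=C/C(C)=C/[C@H](C)CCC[C@@H](OC)[C@H](O[Si](CC)(CC)CC)/C=C/C(C)=C/[C@@H](C)[C@H](O[Si](CC)(CC)CC)[C@H]1OC | intermediate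
57 | tetra-TES macrolide: target with TES ethers at O17, O23, O29, O33 and free (6R,7R)-diol | CCC[C@H](O[Si](CC)(CC)CC)[C@@H](OC)[C@H]1O[C@]1(C)[C@@H](O[Si](CC)(CC)CC)C/C=C/[C@@H]1OC(=O)/C=C/C=C/[C@@H](O)[C@H](O)/C=C/C(C)=C/[C@H](C)CCC[C@@H](OC)[C@H](O[Si](CC)(CC)CC)/C=C/C(C)=C/[C@@H](C)[C@H](O[Si](CC)(CC)CC)[C@H]1OC | intermediate
58 | CNP0328768.3 | CCC[C@H](O)[C@@H](OC)[C@H]1O[C@]1(C)[C@@H](O)C/C=C/[C@@H]1OC(=O)/C=C/C=C/[C@@H](O)[C@H](O)/C=C/C(C)=C/[C@H](C)CCC[C@@H](OC)[C@H](O)/C=C/C(C)=C/[C@@H](C)[C@H](O)[C@H]1OC | target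

**Step count and risks**

Total step count: 33. Longest linear sequence: 16 steps (steps 1–8, then 26–33).

Three steps most likely to fail:

Step 32 (ring closure by ketyl coupling). The risks are the sense of the threo face, erythro material and oligomers. The fallback sets out from 54 and comes back at 57, and moves the control of C6/C7 from the carbon–carbon bond formation to a reduction. The ring is closed with no demand on selectivity (SmI2, THF, −78 °C, high dilution) to give the protected macrocyclic 6,7-diol as a stereoisomer mixture F1. Oxidation with trifluoroacetic anhydride/DMSO and then Et3N gives the macrocyclic 6,7-dione F2. Transfer hydrogenation with RuCl[(S,S)-TsDPEN](p-cymene) and HCO2H/Et3N reduces both ketones under catalyst control to the threo (6R,7R)-diol, the way benzil gives threo-hydrobenzoin, and this is 57.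

Step 29 (configuration at C25). The α-methoxy β-silyloxy aldehyde may give a poor 25S:25R ratio. The fallback sets out from the coupling of 50 with 40 and comes back at 51, and sets C25 by reduction instead of addition. The coupling product is taken on as the C25 epimer mixture F3 and oxidised with Dess–Martin periodinane/NaHCO3 to the C25 enone F4. Zn(BH4)2 in Et2O at −78 °C then reduces the ketone 1,2 through a zinc chelate between the C25 carbonyl and the C24 methoxy oxygen, with hydride entering from the open face, which gives the 24,25-anti alcohol 51.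

Step 22 (Shi epoxidation). The alkene carries oxygen on both allylic carbons and may react slowly or with low face selectivity. The fallback sets out from 32 and comes back at 38, and makes the epoxide by a hydroxyl-directed titanium epoxidation before C29 is set. NaBH4/CeCl3·7H2O in MeOH reduces 32 to the allylic alcohol F5. Sharpless epoxidation (Ti(OiPr)4, D-(−)-diisopropyl tartrate, t-BuOOH, 4 Å sieves, CH2Cl2, −20 °C) gives the epoxy alcohol F6. SO3·pyridine, DMSO and i-Pr2NEt give the epoxy aldehyde F7. Allenylborane 35, made from 33 as in step 20, adds at −100 °C under reagent control to give the epoxy homopropargylic alcohol F8. TESOTf/2,6-lutidine then gives 38.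

**Further compounds**

F1 | step 32 | protected macrocyclic 6,7-diol, stereoisomer mixture at C6 and C7 | CCC[C@H](O[Si](CC)(CC)CC)[C@@H](OC)[C@H]1O[C@]1(C)[C@@H](O[Si](CC)(CC)CC)C/C=C/[C@@H]1OC(=O)/C=C/C=C/C(O)C(O)/C=C/C(C)=C/[C@H](C)CCC[C@@H](OC)[C@H](O[Si](CC)(CC)CC)/C=C/C(C)=C/[C@@H](C)[C@H](O[Si](CC)(CC)CC)[C@H]1OC
F2 | step 32 | protected macrocyclic 6,7-dione | CCC[C@H](O[Si](CC)(CC)CC)[C@@H](OC)[C@H]1O[C@]1(C)[C@@H](O[Si](CC)(CC)CC)C/C=C/[C@@H]1OC(=O)/C=C/C=C/C(=O)C(=O)/C=C/C(C)=C/[C@H](C)CCC[C@@H](OC)[C@H](O[Si](CC)(CC)CC)/C=C/C(C)=C/[C@@H](C)[C@H](O[Si](CC)(CC)CC)[C@H]1OC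
F3 | step 29 | C25 epimer mixture of 51 | CCC[C@H](O[Si](CC)(CC)CC)[C@@H](OC)[C@H]1O[C@]1(C)[C@@H](O[Si](CC)(CC)CC)C/C=C/C(O)[C@H](OC)[C@@H](O[Si](CC)(CC)CC)[C@H](C)/C=C(C)/C=C/[C@@H](O[Si](CC)(CC)CC)[C@H](OC)CCC[C@@H](C)/C=C(C)/C=C/C(=O)N(C)OC
F4 | step 29 | C25 enone (ketone at C25 conjugated with C26=C27) | CCC[C@H](O[Si](CC)(CC)CC)[C@@H](OC)[C@H]1O[C@]1(C)[C@@H](O[Si](CC)(CC)CC)C/C=C/C(=O)[C@H](OC)[C@@H](O[Si](CC)(CC)CC)[C@H](C)/C=C(C)/C=C/[C@@H](O[Si](CC)(CC)CC)[C@H](OC)CCC[C@@H](C)/C=C(C)/C=C/C(=O)N(C)OC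
F5 | step 22 | (2E,4S,5S)-4-methoxy-2-methyl-5-(triethylsilyloxy)oct-2-en-1-ol | CCC[C@H](O[Si](CC)(CC)CC)[C@@H](OC)/C=C(C)/CO
F6 | step 22 | 2,3-epoxy alcohol of F5 (epoxide as C30/C31 of the target) | CCC[C@H](O[Si](CC)(CC)CC)[C@@H](OC)[C@H]1O[C@]1(C)CO
F7 | step 22 | epoxy aldehyde from F6 (C29 CHO) | CCC[C@H](O[Si](CC)(CC)CC)[C@@H](OC)[C@H]1O[C@]1(C)C=O
F8 | step 22 | epoxy homopropargylic alcohol (free 29-OH, 29S) | CCC[C@H](O[Si](CC)(CC)CC)[C@@H](OC)[C@H]1O[C@]1(C)[C@@H](O)CC#C
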